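**Strategy.** Ring B, the six-membered lactone, is read as one molecule of CO2 inserted between aryl carbon C8a and the carbinol carbon C3. The precursor is an open-chain ortho-bromoaryl compound whose homobenzylic C3 carries a tosylate of the opposite, (S), configuration. In one flask, bromine–lithium exchange at C8a, capture of CO2 (C8a–C1 bond) and intramolecular SN2 attack of the new carboxylate oxygen on C3 with inversion (O2–C3 bond) close the lactone. The step exploits the C1(=O)–O2 carboxyl unit that bridges C8a, ortho to the C8 oxygen, and the sp3 stereocenter C3. The (R)-mevalonate ester is attached afterwards; benzyl and silyl groups are removed last.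

Key step: step 8

Assumptions: isochromanone numbering is used (C1 carbonyl, O2, C3 carbinol, C4 benzylic CH2, C4a/C8a ring fusion, C5 and C8 oxygenated). Compounds 1, 2, 7 and 16 are taken as commercial. The (S,S)-enantiomer of the salen cobalt catalyst is taken as the one that leaves (S)-configured monoalkyl oxiranes unreacted; if the opposite sense holds, the (R,R)-catalyst is used.

**Step 1**
Reactants: 1 (S)-propylene oxide; 2 but-3-en-1-ylmagnesium bromide
Product: 3 (S)-hept-6-en-2-ol
Conditions: CuI (10 mol %), THF, –30 → 0 °C; aq NH4Cl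
Reagents that add atoms: none
Why: Copper-catalysed Grignard opening of the terminal epoxide at its CH2 carbon leaves the C–O bond of the stereocenter untouched, so the (S) configuration comes from 1.

**Step 2**
Reactants: 3 (S)-hept-6-en-2-ol
Product: 4 tert-butyl[(2S)-hept-6-en-2-yloxy]dimethylsilane
Conditions: TBSCl, imidazole, DMF, rt
Reagents that add atoms: tert-butyldimethylsilyl chloride, CC(C)(C)[Si](C)(C)Cl
Why: Standard silylation of a secondary alcohol gives an ether that should survive peracid, BF3 at low temperature and organolithium reagents.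

**Step 3**
Reactants: 4 tert-butyl[(2S)-hept-6-en-2-yloxy]dimethylsilane
Product: 5 tert-butyldimethyl{[(2S)-5-(oxiran-2-yl)pentan-2-yl]oxy}silane (both epimers at the oxirane carbon)
Conditions: mCPBA, NaHCO3, CH2Cl2, 0 °C → rt
Reagents that add atoms: meta-chloroperoxybenzoic acid, OOC(=O)c1cccc(Cl)c1
Why: Prilezhaev epoxidation of the terminal alkene is expected to show no facial control from the remote stereocenter, so both oxirane epimers should form and are resolved in the next step.

**Step 4**
Reactants: 5 epimeric epoxide mixture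
Product: 6 tert-butyldimethyl{[(2S)-5-[(2S)-oxiran-2-yl]pentan-2-yl]oxy}silane
Conditions: (S,S)-(salen)Co(OAc) (0.5 mol %, trivalent cobalt; salen = N,N′-bis(3,5-di-tert-butylsalicylidene)cyclohexane-1,2-diamine dianion), H2O (0.55 equiv), THF, 0 °C → rt; chromatography
Reagents that add atoms: none
Why: Jacobsen hydrolytic kinetic resolution should hydrolyse only the (2R)-oxirane epimer, so catalyst control leaves the (2S)-oxirane, which is separated from the polar diol.

**Step 5**
Reactants: 7 2-bromobenzene-1,4-diol (bromohydroquinone)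
Product: 8 1,4-bis(benzyloxy)-2-bromobenzene
Conditions: BnBr (2.3 equiv), K2CO3, DMF, argon, rt → 50 °C
Reagents that add atoms: benzyl bromide, BrCc1ccccc1
Why: Williamson etherification of both phenols installs groups that tolerate organolithium chemistry and are removable by neutral hydrogenolysis at the end.

**Step 6**
Reactants: 8 1,4-bis(benzyloxy)-2-bromobenzene; 6 (2S)-oxirane
Product: 10 (2S,6S)-1-[3,6-bis(benzyloxy)-2-bromophenyl]-6-[(tert-butyldimethylsilyl)oxy]heptan-2-ol, via 3,6-bis(benzyloxy)-2-bromophenyllithium 9 (not isolated)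
Conditions: LiN(iPr)2 (1.1 equiv), THF, –78 °C, 1 h; then 6, BF3·OEt2 (2.2 equiv), –78 °C; aq NaHCO3
Reagents that add atoms: none
Why: Directed ortho-lithiation removes the most acidic ring hydrogen, flanked by Br and OBn, and the BF3-promoted opening of the terminal epoxide by the aryllithium at CH2 carries the (2S) oxirane configuration unchanged into the carbinol.

**Step 7**
Reactants: 10 bromo alcohol
Product: 11 (2S,6S)-1-[3,6-bis(benzyloxy)-2-bromophenyl]-6-[(tert-butyldimethylsilyl)oxy]heptan-2-yl 4-methylbenzenesulfonate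
Conditions: TsCl, Et3N, DMAP (cat.), CH2Cl2, 0 °C → rt
Reagents that add atoms: 4-methylbenzenesulfonyl chloride, Cc1ccc(cc1)S(=O)(=O)Cl
Why: O-sulfonylation forms only an O–S bond, so the (S) configuration is retained, and the tosyl group has no acidic α-hydrogen that an organolithium could remove.

**Step 8**
Reactants: 11 bromo tosylate
Product: 14 (3R)-5,8-bis(benzyloxy)-3-[(4S)-4-[(tert-butyldimethylsilyl)oxy]pentyl]isochroman-1-one, via aryllithium 12 (not isolated), via lithium benzoate 13 (not isolated)
Conditions: t-BuLi (2.1 equiv), THF/Et2O, –100 °C, 5 min; CO2 (dry, excess), –100 → –78 °C; then rt, DMF, 50 °C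
Reagents that add atoms: carbon dioxide, O=C=O
Why: Bromine–lithium exchange with t-BuLi at –100 °C should be faster than any attack of an organolithium on the secondary tosylate, and aryllithium 12 is carboxylated at once by CO2 to lithium benzoate 13, which forms the C8a–C1 bond. On warming in DMF the carboxylate oxygen displaces the tosylate at C3 intramolecularly, which forms the O2–C3 bond; the closest known reaction type is the Parham halogen–lithium exchange and carboxylation of bromoaryl alkyl halides followed by carboxylate SN2 lactonisation. Ring B closes in the 6-exo-tet mode. The C3 stereocenter is set by stereospecific inversion, the (S)-tosylate fixed by the resolved epoxide giving the (3R)-lactone. The step needs exchange at C–Br to outrun reaction at the sulfonate, which the low temperature, the second equivalent of t-BuLi (it destroys t-BuBr) and the non-enolisable tosyl group should secure. It also needs substitution to outrun elimination towards the styrene and aryl-assisted ionisation, which the weakly basic, intramolecular carboxylate in a dipolar aprotic solvent should secure.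

**Step 9**
Reactants: 14 silyl ether lactone
Product: 15 (3R)-5,8-bis(benzyloxy)-3-[(4S)-4-hydroxypentyl]isochroman-1-one
Conditions: HF·pyridine, pyridine/THF, 0 °C → rt
Reagents that add atoms: none
Why: Fluoride-mediated desilylation should free the secondary alcohol while the lactone and aryl benzyl ethers stay intact.

**Step 10**
Reactants: 16 (R)-mevalonolactone
Product: 17 potassium (3R)-3,5-dihydroxy-3-methylpentanoate
Conditions: KOH (1.0 equiv), H2O/MeOH, rt; evaporate to dryness
Reagents that add atoms: potassium hydroxide, [K+].[OH-]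
Why: Saponification opens the lactone without touching the quaternary stereocenter.

**Step 11**
Reactants: 17 potassium (R)-mevalonate
Product: 20 (3R)-5-[(tert-butyldimethylsilyl)oxy]-3-hydroxy-3-methylpentanoic acid, via bis-silyl ester 18 (not isolated), via potassium carboxylate 19 (not isolated)
Conditions: TBSCl (2.3 equiv), imidazole, DMF, rt; then K2CO3, MeOH/H2O/THF, rt; cold aq KHSO4 to pH 4
Reagents that add atoms: tert-butyldimethylsilyl chloride, CC(C)(C)[Si](C)(C)Cl
Why: Silylation should take place at the primary hydroxyl and the carboxylate but not at the tertiary hydroxyl, and the labile silyl ester is then cleaved selectively by mild carbonate hydrolysis.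

**Step 12**
Reactants: 15 secondary alcohol; 20 protected mevalonic acid
Product: 21 (2S)-5-[(3R)-5,8-bis(benzyloxy)-1-oxoisochroman-3-yl]pentan-2-yl (3R)-5-[(tert-butyldimethylsilyl)oxy]-3-hydroxy-3-methylpentanoate
Conditions: EDC·HCl, DMAP, CH2Cl2, 0 °C → rt
Reagents that add atoms: none
Why: Steglich-type carbodiimide esterification forms the acyl–oxygen bond, so the carbinol configuration is retained, and the tertiary hydroxyl is too hindered to compete.

**Step 13**
Reactants: 21 silyl-protected ester
Product: 22 (2S)-5-[(3R)-5,8-bis(benzyloxy)-1-oxoisochroman-3-yl]pentan-2-yl (3R)-3,5-dihydroxy-3-methylpentanoate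
Conditions: HF·pyridine, pyridine/THF, 0 °C
Reagents that add atoms: none
Why: Buffered fluoride desilylation should remove the primary silyl ether quickly under conditions too mild for translactonisation of the mevalonate ester.

**Step 14**
Reactants: 22 bis(benzyl ether)
Product: 23 Aspergimarin C
Conditions: H2 (1 atm), Pd/C, EtOAc, rt; filter under argon
Reagents that add atoms: none
Why: Neutral hydrogenolysis of the two aryl benzyl ethers should release the hydroquinone without affecting the lactone, the ester, the alcohols or any stereocenter.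

**Compound list**

1 | (S)-propylene oxide | C[C@H]1CO1 | starting material
2 | but-3-en-1-ylmagnesium bromide | C=CCC[Mg]Br | starting material
3 | (S)-hept-6-en-2-ol | C[C@H](O)CCCC=C | intermediate
4 | tert-butyl[(2S)-hept-6-en-2-yloxy]dimethylsilane | C[C@H](O[Si](C)(C)C(C)(C)C)CCCC=C | intermediate
5 | tert-butyldimethyl{[(2S)-5-(oxiran-2-yl)pentan-2-yl]oxy}silane, both oxirane epimers | C[C@H](O[Si](C)(C)C(C)(C)C)CCCC1CO1 | intermediate
6 | tert-butyldimethyl{[(2S)-5-[(2S)-oxiran-2-yl]pentan-2-yl]oxy}silane | C[C@H](O[Si](C)(C)C(C)(C)C)CCC[C@H]1CO1 | intermediate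
7 | 2-bromobenzene-1,4-diol | Oc1ccc(O)c(Br)c1 | starting material
8 | 1,4-bis(benzyloxy)-2-bromobenzene | Brc1cc(OCc2ccccc2)ccc1OCc1ccccc1 | intermediate
9 | 3,6-bis(benzyloxy)-2-bromophenyllithium | [Li]c1c(Br)c(OCc2ccccc2)ccc1OCc1ccccc1 | intermediate
10 | (2S,6S)-1-[3,6-bis(benzyloxy)-2-bromophenyl]-6-[(tert-butyldimethylsilyl)oxy]heptan-2-ol | C[C@H](O[Si](C)(C)C(C)(C)C)CCC[C@H](O)Cc1c(Br)c(OCc2ccccc2)ccc1OCc1ccccc1 | intermediate
11 | (2S,6S)-1-[3,6-bis(benzyloxy)-2-bromophenyl]-6-[(tert-butyldimethylsilyl)oxy]heptan-2-yl 4-methylbenzenesulfonate | C[C@H](O[Si](C)(C)C(C)(C)C)CCC[C@H](OS(=O)(=O)c1ccc(C)cc1)Cc1c(Br)c(OCc2ccccc2)ccc1OCc1ccccc1 | intermediate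
12 | 3,6-bis(benzyloxy)-2-[(2S,6S)-6-[(tert-butyldimethylsilyl)oxy]-2-(tosyloxy)heptyl]phenyllithium | C[C@H](O[Si](C)(C)C(C)(C)C)CCC[C@H](OS(=O)(=O)c1ccc(C)cc1)Cc1c([Li])c(OCc2ccccc2)ccc1OCc1ccccc1 | intermediate
13 | lithium 3,6-bis(benzyloxy)-2-[(2S,6S)-6-[(tert-butyldimethylsilyl)oxy]-2-(tosyloxy)heptyl]benzoate | C[C@H](O[Si](C)(C)C(C)(C)C)CCC[C@H](OS(=O)(=O)c1ccc(C)cc1)Cc1c(C(=O)[O-])c(OCc2ccccc2)ccc1OCc1ccccc1.[Li+] | intermediate
14 | (3R)-5,8-bis(benzyloxy)-3-[(4S)-4-[(tert-butyldimethylsilyl)oxy]pentyl]isochroman-1-one | C[C@H](O[Si](C)(C)C(C)(C)C)CCC[C@@H]1Cc2c(OCc3ccccc3)ccc(OCc3ccccc3)c2C(=O)O1 | intermediate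
15 | (3R)-5,8-bis(benzyloxy)-3-[(4S)-4-hydroxypentyl]isochroman-1-one | C[C@H](O)CCC[C@@H]1Cc2c(OCc3ccccc3)ccc(OCc3ccccc3)c2C(=O)O1 | intermediate
16 | (R)-mevalonolactone | C[C@@]1(O)CCOC(=O)C1 | starting material
17 | potassium (3R)-3,5-dihydroxy-3-methylpentanoate | C[C@@](O)(CCO)CC(=O)[O-].[K+] | intermediate
18 | tert-butyldimethylsilyl (3R)-5-[(tert-butyldimethylsilyl)oxy]-3-hydroxy-3-methylpentanoate | C[C@@](O)(CCO[Si](C)(C)C(C)(C)C)CC(=O)O[Si](C)(C)C(C)(C)C | intermediate
19 | potassium (3R)-5-[(tert-butyldimethylsilyl)oxy]-3-hydroxy-3-methylpentanoate | C[C@@](O)(CCO[Si](C)(C)C(C)(C)C)CC(=O)[O-].[K+] | intermediate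
20 | (3R)-5-[(tert-butyldimethylsilyl)oxy]-3-hydroxy-3-methylpentanoic acid | C[C@@](O)(CCO[Si](C)(C)C(C)(C)C)CC(=O)O | intermediate
21 | (2S)-5-[(3R)-5,8-bis(benzyloxy)-1-oxoisochroman-3-yl]pentan-2-yl (3R)-5-[(tert-butyldimethylsilyl)oxy]-3-hydroxy-3-methylpentanoate | C[C@@H](CCC[C@@H]1Cc2c(OCc3ccccc3)ccc(OCc3ccccc3)c2C(=O)O1)OC(=O)C[C@](C)(O)CCO[Si](C)(C)C(C)(C)C | intermediate
22 | (2S)-5-[(3R)-5,8-bis(benzyloxy)-1-oxoisochroman-3-yl]pentan-2-yl (3R)-3,5-dihydroxy-3-methylpentanoate | C[C@@H](CCC[C@@H]1Cc2c(OCc3ccccc3)ccc(OCc3ccccc3)c2C(=O)O1)OC(=O)C[C@](C)(O)CCO | intermediate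
23 | Aspergimarin C, (2S)-5-[(3R)-5,8-dihydroxy-1-oxoisochroman-3-yl]pentan-2-yl (3R)-3,5-dihydroxy-3-methylpentanoate | C[C@@H](CCC[C@@H]1Cc2c(O)ccc(O)c2C(=O)O1)OC(=O)C[C@](C)(O)CCO | target

**Step count and risks**

Total step count: 14. Longest linear sequence: 11 steps (steps 1, 2, 3, 4, 6, 7, 8, 9, 12, 13, 14, from (S)-propylene oxide).

Steps most likely to fail:

1. Step 8. The aryllithium may attack the sulfonate (sulfonyl transfer or four-membered cycloalkylation) before CO2 is captured. During the warm stage, elimination to the styrene or aryl-assisted ionisation may erode the inversion. The fallback separates the two bond formations and closes the ring by a Mitsunobu reaction. It sets out from 10: n-BuLi (1.0 equiv, –78 °C) forms the alkoxide, t-BuLi (2.1 equiv, –100 °C) then CO2 carboxylates C8a, and cold work-up at pH 5 should give 3,6-bis(benzyloxy)-2-[(2S,6S)-6-[(tert-butyldimethylsilyl)oxy]-2-hydroxyheptyl]benzoic acid F1. F1 is used at once, because spontaneous lactonisation would proceed with retention. PPh3 and DIAD in THF at 0 °C activate the C3 hydroxyl as its oxyphosphonium ion, and the carboxylate displaces it with inversion. The fallback comes back to the route at 14.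

2. Step 6. The ortho-bromoaryllithium may lose LiBr to the aryne on local warming, the benzylic positions of the ethers may be deprotonated in competition, and the amine may bind BF3 so that the epoxide is opened slowly. The fallback replaces deprotonation by halogen–magnesium exchange and BF3 activation by copper catalysis. It sets out from epoxide 6 and a new aryl partner. Bromine addition to p-benzoquinone (CHCl3, 0 °C) should give 5,6-dibromocyclohex-2-ene-1,4-dione F2, and acid-promoted enolisation (H2SO4) should give 2,3-dibromobenzene-1,4-diol F3. BnBr and K2CO3 in DMF then give 1,4-bis(benzyloxy)-2,3-dibromobenzene F4. Mono-exchange with iPrMgCl·LiCl (THF, –40 °C) should give [3,6-bis(benzyloxy)-2-bromophenyl]magnesium chloride F5. CuI-catalysed opening of 6 at –30 °C at the CH2 carbon comes back to the route at 10.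

3. Step 12. The activated β-hydroxy acid may dehydrate or close to a β-lactone, the O-acylisourea may rearrange to the N-acylurea, and acylation of the hindered secondary alcohol may be slow. The fallback uses a fully protected acyl donor and mixed-anhydride activation. It sets out from 20 and 15. TESOTf (2.2 equiv) and 2,6-lutidine in CH2Cl2 should give triethylsilyl (3R)-5-[(tert-butyldimethylsilyl)oxy]-3-methyl-3-[(triethylsilyl)oxy]pentanoate F6. K2CO3 in MeOH/H2O cleaves its silyl ester to (3R)-5-[(tert-butyldimethylsilyl)oxy]-3-methyl-3-[(triethylsilyl)oxy]pentanoic acid F7. Yamaguchi esterification with 15 (2,4,6-trichlorobenzoyl chloride, Et3N, then DMAP, toluene) should give (2S)-5-[(3R)-5,8-bis(benzyloxy)-1-oxoisochroman-3-yl]pentan-2-yl (3R)-5-[(tert-butyldimethylsilyl)oxy]-3-methyl-3-[(triethylsilyl)oxy]pentanoate F8. HF·pyridine removes both silyl groups, and the fallback comes back to the route at 22.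

**Further compounds**

F1 | step 8 | 3,6-bis(benzyloxy)-2-[(2S,6S)-6-[(tert-butyldimethylsilyl)oxy]-2-hydroxyheptyl]benzoic acid | C[C@H](O[Si](C)(C)C(C)(C)C)CCC[C@H](O)Cc1c(C(=O)O)c(OCc2ccccc2)ccc1OCc1ccccc1
F2 | step 6 | 5,6-dibromocyclohex-2-ene-1,4-dione (racemic trans) | O=C1C=CC(=O)C(Br)C1Br
F3 | step 6 | 2,3-dibromobenzene-1,4-diol | Oc1ccc(O)c(Br)c1Br
F4 | step 6 | 1,4-bis(benzyloxy)-2,3-dibromobenzene | Brc1c(Br)c(OCc2ccccc2)ccc1OCc1ccccc1
F5 | step 6 | [3,6-bis(benzyloxy)-2-bromophenyl]magnesium chloride | Cl[Mg]c1c(Br)c(OCc2ccccc2)ccc1OCc1ccccc1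
F6 | step 12 | triethylsilyl (3R)-5-[(tert-butyldimethylsilyl)oxy]-3-methyl-3-[(triethylsilyl)oxy]pentanoate | C[C@@](O[Si](CC)(CC)CC)(CCO[Si](C)(C)C(C)(C)C)CC(=O)O[Si](CC)(CC)CC
F7 | step 12 | (3R)-5-[(tert-butyldimethylsilyl)oxy]-3-methyl-3-[(triethylsilyl)oxy]pentanoic acid | C[C@@](O[Si](CC)(CC)CC)(CCO[Si](C)(C)C(C)(C)C)CC(=O)O
F8 | step 12 | (2S)-5-[(3R)-5,8-bis(benzyloxy)-1-oxoisochroman-3-yl]pentan-2-yl (3R)-5-[(tert-butyldimethylsilyl)oxy]-3-methyl-3-[(triethylsilyl)oxy]pentanoate | C[C@@H](CCC[C@@H]1Cc2c(OCc3ccccc3)ccc(OCc3ccccc3)c2C(=O)O1)OC(=O)C[C@](C)(O[Si](CC)(CC)CC)CCO[Si](C)(C)C(C)(C)C
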